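**Retrosynthetic overview**
- Feature: along C2–C3–C4–C4a–C5–C6–C7–C8–C8a of the chromone, oxygen sits on every second carbon (C2, C4, C5, C7, C8a) and C8 carries the methyl. The bicycle is therefore a folded, C8-methylated linear polyketone that begins with a C32 fatty acyl unit.
- Both rings are cut in one operation, C4a–C8a (benzene ring, Claisen) and O1–C2 (pyranone ring, cyclodehydration). This leads to a tetraketo ester stored as its lactone, a 4-hydroxy-3-methyl-2-pyrone with a 2,4-dioxopentatriacontyl chain on C6.
- The side chain is cut at the future C2–C3 bond (terminal acylation of a pyrone trianion with the C32 Weinreb amide) and at the future C4–C4a bond (acetylation of the 6-methyl dianion).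
- The future C8 methyl is put on C3 of 4-hydroxy-6-methyl-2-pyrone first, by sulfanylmethylation and desulfurisation.
- Ring order: pyrone (bought), then benzene ring (C4a–C8a), then pyranone ring (O1–C2), the last two in one flask.

Key step: step 6

Remark: the polycarbonyl compounds are drawn as keto tautomers; they are expected to be largely enolised, which changes no atom count.

**Step 1**
Reactants: 1 4-hydroxy-6-methyl-2H-pyran-2-one
Product: 2 4-hydroxy-6-methyl-3-[(phenylsulfanyl)methyl]-2H-pyran-2-one
Conditions: (CH2O)n (1.5 equiv), PhSH (2 equiv), piperidine (cat.), AcOH (cat.), EtOH, 60 °C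
Reagents that add atoms: formaldehyde (as paraformaldehyde), C=O; thiophenol, Sc1ccccc1
Why: Knoevenagel condensation at the nucleophilic C3 of the pyrone followed by conjugate (thia-Michael) addition of thiophenol is a known three-component C3-alkylation of 4-hydroxy-2-pyrones, and excess thiol should outrun addition of a second pyrone.

**Step 2**
Reactants: 2 4-hydroxy-6-methyl-3-[(phenylsulfanyl)methyl]-2H-pyran-2-one
Product: 3 4-hydroxy-3,6-dimethyl-2H-pyran-2-one
Conditions: Raney Ni (W-2, acetone-deactivated), EtOH, reflux, short reaction time
Reagents that add atoms: none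
Why: Raney Ni reductive desulfurisation cleaves the C–S bonds and leaves the C3 methyl, while the enolised 2-pyrone ring should not be hydrogenated under these brief conditions.

**Step 3**
Reactants: 3 4-hydroxy-3,6-dimethyl-2H-pyran-2-one; 4 N-methoxy-N-methylacetamide
Product: 5 4-hydroxy-3-methyl-6-(2-oxopropyl)-2H-pyran-2-one
Conditions: LiN(i-Pr)2 (commercial solution, 2.4 equiv), THF, −78 °C; then 4 (1.2 equiv), −78 to 0 °C; cold aq HCl
Reagents that add atoms: none
Why: Two equivalents of amide base give the O,C-dianion at the vinylogous 6-methyl group (Harris-type pyrone dianion), and its carbanion is acylated by the Weinreb amide, whose chelated tetrahedral intermediate lasts until the acid quench and so prevents double addition and proton transfer from the product.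

**Step 4**
Reactants: 6 dotriacontanoic acid
Product: 8 N-methoxy-N-methyldotriacontanamide, via dotriacontanoyl chloride 7 (not isolated)
Conditions: (COCl)2, DMF (cat.), CH2Cl2–toluene, 40 °C; evaporate; then MeNHOMe·HCl, Et3N, CH2Cl2, 0 °C to rt
Reagents that add atoms: N,O-dimethylhydroxylamine hydrochloride, CNOC.Cl; oxalyl chloride, O=C(Cl)C(=O)Cl (chlorine of 7 only)
Why: Acid chloride formation under DMF catalysis followed by amidation is the standard Weinreb amide synthesis, and the saturated chain carries no other reactive group.

**Step 5**
Reactants: 5 4-hydroxy-3-methyl-6-(2-oxopropyl)-2H-pyran-2-one (1.2 equiv); 8 N-methoxy-N-methyldotriacontanamide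
Product: 9 4-hydroxy-3-methyl-6-(2,4-dioxopentatriacontyl)-2H-pyran-2-one
Conditions: LiN(i-Pr)2 (commercial solution, 3.2 equiv per 5), THF, −78 to 0 °C; then 8 as a warm THF solution, 0 °C to rt; cold 1 M HCl
Reagents that add atoms: none
Why: Three equivalents of base give the trianion, and by the Hauser rule the last-formed terminal carbanion (the former acetyl methyl) is acylated selectively in a Claisen-type condensation with the Weinreb amide, whose stable chelate keeps the diketone product from consuming trianion.

**Step 6**
Reactants: 9 4-hydroxy-3-methyl-6-(2,4-dioxopentatriacontyl)-2H-pyran-2-one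
Product: 12 2-hentriacontyl-5,7-dihydroxy-8-methyl-4H-chromen-4-one, via tetraketo methyl ester 10 (not isolated), via aryl 1,3-diketone 11 (not isolated)
Conditions: Mg(OMe)2 (8 equiv), MeOH–THF (degassed), reflux, N2; then 2 M HCl to pH 1, MeOH–THF–H2O, 40 °C
Reagents that add atoms: magnesium methoxide, C[O-].[Mg+2].C[O-] (methoxy group of 10 only; it leaves again as methanol)
Why: Methoxide adds to the lactone carbonyl (pyrone C2, the future C8a) and opens the ring to the magnesium-chelated tetraketo ester 10, whose doubly activated methylene between the future C5 and C4 carbonyls (future C4a) attacks the ester carbonyl in a Claisen (Dieckmann-type) condensation, and the product aromatises by enolisation to the 3-methylphloroglucinol 11. On acidification the C8a hydroxyl adds to the C2 ketone and water is lost, which gives the 4-pyranone ring. The closest known reactions are the Mg(OMe)2-induced conversion of 6-(2-oxoalkyl)-4-hydroxy-2-pyrones and 3,5,7-triketo esters into acylphloroglucinols and the acid cyclodehydration of o-hydroxyaryl 1,3-diketones to chromones. Both closures are 6-exo-trig (C4a onto the C8a ester carbonyl for the benzene ring; O1 onto the C2 carbonyl for the pyranone ring), and no stereocentre is formed. Claisen folding has to win over aldol folding: the lactone keeps C8a, C7 and C5 masked until methanolysis, magnesium chelation of the 1,3-dicarbonyl units lowers the electrophilicity of the ketones so that the ester is the acceptor, and the methyl on the future C8 makes any aldol adduct from that carbon quaternary, unable to aromatise and therefore reversible. Closure through the hydroxyl beside the methyl (8-methyl series) and not through the other ortho hydroxyl (6-methyl series) is expected as the kinetic course known for C-methylphloroacylphenones, dilute HCl at 40 °C should not reopen and isomerise the pyranone, and an HMBC correlation from the chelated 5-OH proton to a protonated C6 should distinguish the 8-methyl chromone from its 6-methyl isomer.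

**Compound list**
1 | 4-hydroxy-6-methyl-2H-pyran-2-one | Cc1cc(O)cc(=O)o1 | starting material
2 | 4-hydroxy-6-methyl-3-[(phenylsulfanyl)methyl]-2H-pyran-2-one | Cc1cc(O)c(CSc2ccccc2)c(=O)o1 | intermediate
3 | 4-hydroxy-3,6-dimethyl-2H-pyran-2-one | Cc1cc(O)c(C)c(=O)o1 | intermediate
4 | N-methoxy-N-methylacetamide | CON(C)C(C)=O | starting material
5 | 4-hydroxy-3-methyl-6-(2-oxopropyl)-2H-pyran-2-one | CC(=O)Cc1cc(O)c(C)c(=O)o1 | intermediate
6 | dotriacontanoic acid | CCCCCCCCCCCCCCCCCCCCCCCCCCCCCCCC(=O)O | starting material
7 | dotriacontanoyl chloride | CCCCCCCCCCCCCCCCCCCCCCCCCCCCCCCC(=O)Cl | intermediate (not isolated)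
8 | N-methoxy-N-methyldotriacontanamide | CCCCCCCCCCCCCCCCCCCCCCCCCCCCCCCC(=O)N(C)OC | intermediate
9 | 4-hydroxy-3-methyl-6-(2,4-dioxopentatriacontyl)-2H-pyran-2-one | CCCCCCCCCCCCCCCCCCCCCCCCCCCCCCCC(=O)CC(=O)Cc1cc(O)c(C)c(=O)o1 | intermediate
10 | methyl 2-methyl-3,5,7,9-tetraoxotetracontanoate (racemic, labile C2; magnesium chelate in the flask) | CCCCCCCCCCCCCCCCCCCCCCCCCCCCCCCC(=O)CC(=O)CC(=O)CC(=O)C(C)C(=O)OC | intermediate (not isolated)
11 | 1-(2,4,6-trihydroxy-3-methylphenyl)tetratriacontane-1,3-dione | CCCCCCCCCCCCCCCCCCCCCCCCCCCCCCCC(=O)CC(=O)c1c(O)cc(O)c(C)c1O | intermediate (not isolated)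
12 | 2-hentriacontyl-5,7-dihydroxy-8-methyl-4H-chromen-4-one | CCCCCCCCCCCCCCCCCCCCCCCCCCCCCCCc1cc(=O)c2c(O)cc(O)c(C)c2o1 | target

**Count**
Total steps: 6. Longest linear sequence: 5 (steps 1, 2, 3, 5, 6); step 4 is a one-step branch.

**Steps most likely to fail**

1. Step 6. Three processes may compete:
   - aldol closure of the intact pyrone from its C5 onto the terminal ketone before the lactone is opened, followed by dehydration (coumarin-type folding);
   - aldol folding of the opened chain;
   - cyclodehydration through the hydroxyl remote from the methyl (6-methyl series).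

   Fallback (sets out from 8, returns at 12): the benzene ring is bought instead of folded. Purchased 1-(2-hydroxy-4,6-dimethoxy-3-methylphenyl)ethan-1-one F1 is converted into its O,C-dianion with LiN(SiMe3)2 (3 equiv, THF, −78 to 0 °C) and C-acylated with 8 to give 1-(2-hydroxy-4,6-dimethoxy-3-methylphenyl)tetratriacontane-1,3-dione F2. Catalytic H2SO4 in AcOH at 80 °C should close the only free hydroxyl, the one beside the methyl, onto the diketone to give 2-hentriacontyl-5,7-dimethoxy-8-methyl-4H-chromen-4-one F3. BBr3 in CH2Cl2 (−78 °C to rt) should then cleave both methyl ethers to give 12 without the ring opening that hot HI would cause.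

2. Step 5. Three processes may compete:
   - proton transfer from the α-methylene of the amide to the strongly basic terminal carbanion;
   - slow acylation by a poorly soluble C32 electrophile;
   - base-induced breakdown of the N-methoxy amide.

   Fallback (sets out from 8, returns at 9): aldol addition and oxidation replace acylation. LiAlH4 (THF, 0 °C) reduces 8 to dotriacontanal F4. The trianion of 5 (LiN(i-Pr)2, THF, −78 to −20 °C) adds through its terminal carbon to F4 and gives racemic 4-hydroxy-6-(4-hydroxy-2-oxopentatriacontyl)-3-methyl-2H-pyran-2-one F5. 2-Iodoxybenzoic acid in EtOAc at 75 °C oxidises the β-hydroxy ketone to the 1,3-diketone 9.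

3. Step 1. The Knoevenagel intermediate may be captured by a second pyrone (methylene-bridged dimer) instead of the thiol, and the pyrone may be over-reduced in the desulfurisation that follows.

   Fallback (sets out from 4, returns at 3; steps 1 and 2 are left out): the pyrone is built with its methyl in place. Purchased ethyl 2-methyl-3-oxobutanoate F6 is converted into its dianion (NaH, then n-BuLi, THF, 0 °C) and acylated at the terminal methyl with 4 to give ethyl 2-methyl-3,5-dioxohexanoate F7. DBU in refluxing toluene lactonises F7 with loss of ethanol to give 3.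

**Further compounds**
F1 | step 6 | 1-(2-hydroxy-4,6-dimethoxy-3-methylphenyl)ethan-1-one (purchased) | CC(=O)c1c(O)c(C)c(OC)cc1OC
F2 | step 6 | 1-(2-hydroxy-4,6-dimethoxy-3-methylphenyl)tetratriacontane-1,3-dione | CCCCCCCCCCCCCCCCCCCCCCCCCCCCCCCC(=O)CC(=O)c1c(O)c(C)c(OC)cc1OC
F3 | step 6 | 2-hentriacontyl-5,7-dimethoxy-8-methyl-4H-chromen-4-one | CCCCCCCCCCCCCCCCCCCCCCCCCCCCCCCc1cc(=O)c2c(OC)cc(OC)c(C)c2o1
F4 | step 5 | dotriacontanal | CCCCCCCCCCCCCCCCCCCCCCCCCCCCCCCC=O
F5 | step 5 | 4-hydroxy-6-(4-hydroxy-2-oxopentatriacontyl)-3-methyl-2H-pyran-2-one (racemic) | CCCCCCCCCCCCCCCCCCCCCCCCCCCCCCCC(O)CC(=O)Cc1cc(O)c(C)c(=O)o1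
F6 | step 1 | ethyl 2-methyl-3-oxobutanoate (purchased) | CCOC(=O)C(C)C(C)=O
F7 | step 1 | ethyl 2-methyl-3,5-dioxohexanoate | CCOC(=O)C(C)C(=O)CC(C)=O
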